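1. The leftover comes first: at its last reading, at 20.0 min, the ochre run still holds 0.7% of its substrate, and the grey run holds 0% at the same time.

all flasks: substrate 0.011 M; gas phase 0.71 mM (held)

|  | free catalyst | remark | time |
|---|---|---|---|
| ochre | 0.55 mM | run made earlier |  |
| grey | 2.2 mM | run made earlier |  |
| flask | 1.1 mM |  | 30 min |

| run | time / min | target / % | substrate / % |
|---|---|---|---|
| ochre | 1.33 | 5.9 | 74.0 |
| ochre | 4.00 | 17.2 | 43.0 |
| ochre | 6.00 | 25.5 | 28.9 |
| ochre | 10.0 | 37.4 | 11.1 |
| ochre | 15.0 | 43.9 | 2.2 |
| ochre | 20.0 | 45.8 | 0.7 |
| grey | 1.33 | 7.5 | 73.7 |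
| grey | 4.00 | 22.3 | 41.5 |
| grey | 6.00 | 32.5 | 26.6 |
| grey | 10.0 | 47.4 | 7.7 |
| grey | 15.0 | 53.6 | 0.4 |
| grey | 20.0 | 54.2 | 0 |

(standard deviation of a reading: 0.3 percentage points)

- the target standing at 30 min, as a percentage of the substrate charged
- concentration of dissolved gas in solution at 30 min, in percent of saturation

- at the start none of the gas phase is in solution

2. Taking one dissolved gas per target, the refill count of a charge is the substrate charged over the saturation concentration: the number of times a saturated solution must be filled anew to serve every substrate. It is 15.5 for ochre, grey and this flask alike.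

3. Refills spent on target are target times that count: 7.10 in ochre and 8.40 in grey at their last readings.

4. Turned round, a target still rising at 30 min needs substrate still standing then, and a falling one needs target being lost. Yet both runs reach their last readings earlier, and the grey target goes from 53.6% to 54.2% over its final interval. Dissolved gas well short of saturation at 30 min needs a consumer still at work or a very slow refill, and the last substrate readings of the runs stand at 0.7% and 0%.

5. The flask's catalyst is the geometric midpoint of the two runs, so the reckoning takes 7.72 refills, a target of 49.8%.

6. The forecast, slightly higher, gives 50.3% and 99.5%, holding that “Target does not degrade after the substrate is gone”.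

The flask gives 50.9% of target and >99.9% of saturation.

    2 free catalyst → spent catalyst (k = 0.672 M⁻¹ s⁻¹)
    substrate + dissolved gas → uncatalysed product (k = 2.35 M⁻¹ s⁻¹)
    gas phase ⇌ dissolved gas, rate k3*(csat - [dissolved gas]) (kL = 0.0164 s⁻¹)
    substrate + dissolved gas + free catalyst → free catalyst + target (k = 25200 M⁻² s⁻¹)
    2 substrate → self-condensation product (k = 0.144 M⁻¹ s⁻¹)

At 15.0 min the flask's target already stands at 50.1%, with the substrate, its limiting reagent, at 0.981%. The flask's target amounts to 7.89 of its 15.5 refills. A neighbouring flask charged with 0.027 M of substrate has a refill count of 38.0, and its target of 26.3% amounts to 10.0 refills.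

The data come from a simulation for an exercise; scatter was added.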